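Ring numbering used below: C1 (quaternary; methyl and styryl), C2 and C3 (CH2), C4 (=C–CH3), C5 (=CH), C6 (CH–aryl).
1. Cuts, in retrosynthetic order: ring bond C3–C4; the C4=C5 alkene back to an aldehyde at C5; C1–C6 by a [3,3] shift back to an allylic arylacetate; the ester C–O bond; the two aryl–carbon bonds back to 6-bromo-7-methoxycoumarin.
2. Enabling feature: C3–C4 joins an allylic CH2 to the methyl-bearing sp2 carbon of a cis ring alkene, and the C2–C3 pair hangs on quaternary C1. A vinyl group on C1 is therefore a latent C3 borane and a (Z)-2-iodoprop-1-enyl group on C6 a latent C4 electrophile, so the two ends of a 3,4-disubstituted hexa-1,5-diene unit can be joined.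
3. Forward order: bromocoumarin → arylacetic acid and (2E,4E)-aryldienol → ester → Ireland–Claisen rearrangement (C1–C6) → aldehyde → (Z)-iodoalkene → the only carbocycle is closed last.
4. Stereochemistry: both stereocentres arise in the Ireland–Claisen step (chair transition state for the relative, chiral boron enolate for the absolute configuration). Alkene geometries come from syn-hydrostannation (E), the Stork–Zhao olefination (Z) and retention in the cross-couplings.

Key step: step 10

Assumption: the enantiomer of the boron reagent of step 7 that furnishes the (2S,3R) acid is the one used.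
Assumption: compounds 1 and 6, BrZnCH2CO2t-Bu and the bis-sulfonamide (precursor of the boron bromide, made from it with BBr3 before use) are taken as catalogue compounds.

Step 1
Reactants: 1 5-bromo-2-hydroxy-4-methoxybenzaldehyde
Product: 3 6-bromo-7-methoxy-2H-chromen-2-one, via the (Z)-hydroxycinnamate ester 2 (not isolated)
Conditions: Ph3P=CHCO2Et, PhNEt2, 210 °C
Reagents that add atoms: ethyl (triphenylphosphoranylidene)acetate, CCOC(=O)C=P(c1ccccc1)(c1ccccc1)c1ccccc1
Why: Wittig olefination of the salicylaldehyde, then thermal E/Z equilibration and lactonisation of the cis ester with loss of ethanol (Wittig–lactonisation coumarin synthesis); no stereocentre.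

Step 2
Reactants: 3 6-bromo-7-methoxy-2H-chromen-2-one
Product: 4 tert-butyl 2-(7-methoxy-2-oxo-2H-chromen-6-yl)acetate
Conditions: BrZnCH2CO2t-Bu, Pd2(dba)3 (cat.), XPhos (cat.), THF, rt to 50 °C
Reagents that add atoms: (2-tert-butoxy-2-oxoethyl)zinc bromide, CC(C)(C)OC(=O)C[Zn]Br
Why: Negishi-type α-arylation with a Reformatsky zinc enolate, which is neutral enough to leave the base-sensitive lactone alone; no stereocentre.

Step 3
Reactants: 4 tert-butyl 2-(7-methoxy-2-oxo-2H-chromen-6-yl)acetate
Product: 5 2-(7-methoxy-2-oxo-2H-chromen-6-yl)acetic acid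
Conditions: CF3CO2H, CH2Cl2, rt
Reagents that add atoms: none
Why: Acidolysis of the tert-butyl ester (loss of 2-methylpropene) leaves the coumarin lactone untouched.

Step 4
Reactants: 6 (2E)-3-methylpent-2-en-4-yn-1-ol
Product: 7 (2E,4E)-3-methyl-5-(tributylstannyl)penta-2,4-dien-1-ol
Conditions: Bu3SnH, PdCl2(PPh3)2 (cat.), THF, 0 °C
Reagents that add atoms: tributyltin hydride, CCCC[SnH](CCCC)CCCC
Why: Palladium-catalysed syn-hydrostannation of the terminal alkyne should place tin on the terminal carbon and fix the (4E) geometry, while the (2E) alkene is carried over from 6.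

Step 5
Reactants: 7 (2E,4E)-3-methyl-5-(tributylstannyl)penta-2,4-dien-1-ol; 3 6-bromo-7-methoxy-2H-chromen-2-one
Product: 8 6-[(1E,3E)-5-hydroxy-3-methylpenta-1,3-dienyl]-7-methoxy-2H-chromen-2-one
Conditions: Pd2(dba)3 (cat.), AsPh3, NMP, 60 °C
Reagents that add atoms: none
Why: Stille coupling proceeds with retention at the alkenyl carbon and should give the (E,E)-aryldienol with the free alcohol tolerated.

Step 6
Reactants: 5 2-(7-methoxy-2-oxo-2H-chromen-6-yl)acetic acid; 8 the (E,E)-aryldienol
Product: 9 (2E,4E)-5-(7-methoxy-2-oxo-2H-chromen-6-yl)-3-methylpenta-2,4-dienyl 2-(7-methoxy-2-oxo-2H-chromen-6-yl)acetate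
Conditions: DCC, DMAP (cat.), CH2Cl2, 0 °C to rt
Reagents that add atoms: none
Why: Steglich esterification under neutral conditions; no stereocentre.

Step 7
Reactants: 9 the dienyl arylacetate
Product: 12 (2S,3R)-2-(7-methoxy-2-oxo-2H-chromen-6-yl)-3-[(E)-2-(7-methoxy-2-oxo-2H-chromen-6-yl)ethenyl]-3-methylpent-4-enoic acid, via boron enolate 10 (not isolated), via boryl ester 11 (not isolated)
Conditions: trans-2-bromo-4,5-diphenyl-1,3-bis{[3,5-bis(trifluoromethyl)phenyl]sulfonyl}-1,3,2-diazaborolidine (using the enantiomer that gives 12), i-Pr2NEt, CH2Cl2, −78 °C, then rt; aqueous work-up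
Reagents that add atoms: none
Why: Enantioselective Ireland–Claisen rearrangement through a chiral boron enolate: soft enolisation should give the enolate with the aryl group cis to O–B, the chair transition state places the C-2 aryl and the C-3 styryl group pseudo-equatorial so that the (2E) alkene geometry becomes the relative configuration (aryl and styryl trans on the later ring), and the C2-symmetric bis-sulfonamide on boron selects the enolate face, so that both stereocentres are set in one [3,3] shift.

Step 8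
Reactants: 12 the (2S,3R)-acid
Product: 14 (2S,3R)-2-(7-methoxy-2-oxo-2H-chromen-6-yl)-3-[(E)-2-(7-methoxy-2-oxo-2H-chromen-6-yl)ethenyl]-3-methylpent-4-enal, via acid chloride 13 (not isolated)
Conditions: (COCl)2, DMF (cat.), CH2Cl2, 0 °C; then LiAlH(O-t-Bu)3, THF, −78 °C
Reagents that add atoms: none
Why: Acid chloride formation without amine base, then reduction by the hindered hydride at low temperature, should stop at the aldehyde, spare both lactones and leave the aryl-bearing centre untouched (acid chloride to aldehyde reduction).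

Step 9
Reactants: 14 the (2S,3R)-aldehyde
Product: 15 6-[(2Z,4S,5R)-2-iodo-5-[(E)-2-(7-methoxy-2-oxo-2H-chromen-6-yl)ethenyl]-5-methylhepta-2,6-dien-4-yl]-7-methoxy-2H-chromen-2-one
Conditions: EtPPh3I, n-BuLi, THF, 0 °C; I2, −78 °C; NaN(SiMe3)2, −20 °C; then 14, −78 °C
Reagents that add atoms: ethyltriphenylphosphonium iodide, CC[P+](c1ccccc1)(c1ccccc1)c1ccccc1.[I-]; iodine, II
Why: Stork–Zhao olefination: the α-iodo ylide should react under kinetic control through the cis-oxaphosphetane to the (Z)-2-iodoalkene (iodine cis to the chain), with no new stereocentre and with the low temperature limiting enolisation of the α-aryl aldehyde.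

Step 10
Reactants: 15 the (Z)-iodoalkene
Product: 17 6-[(1S,6R)-6-[(E)-2-(7-methoxy-2-oxo-2H-chromen-6-yl)ethenyl]-3,6-dimethylcyclohex-2-en-1-yl]-7-methoxy-2H-chromen-2-one, via B-alkyl-9-BBN 16 (not isolated)
Conditions: 9-BBN, THF, 0 °C to rt; then Pd(dppf)Cl2 (cat.), AsPh3, K3PO4 (aq), DMF, rt; dilute HCl work-up
Reagents that add atoms: none
Why: 9-BBN adds anti-Markovnikov to the only monosubstituted alkene (the vinyl group on C1), making C3 a primary alkylborane; zerovalent palladium then inserts into the C4–I bond with retention, the base-activated borate transfers the primary alkyl group to palladium, and reductive elimination forms the C3–C4 bond. The closest known reaction type is the hydroboration/intramolecular B-alkyl Suzuki–Miyaura cyclisation of haloalkenes that carry a remote terminal alkene to give cycloalkenes. The six-membered ring closes by reductive elimination from a seven-membered alkyl(alkenyl)palladacycle, endocyclic with respect to C4=C5 (both alkene carbons end up in the ring), which is possible only because iodine is cis to C6 in the (Z)-iodoalkene. No stereocentre is created; C1 and C6 are already set and neither is next to a carbonyl group at this stage. The step needs chemoselective hydroboration, which the steric preference of 9-BBN for a terminal vinyl group over the internal styryl, the trisubstituted iodoalkene and the lactone double bonds should secure, and transmetallation faster than Heck insertion into the styryl group or β-hydride elimination, which the wide-bite-angle dppf ligand, AsPh3 and room temperature should secure.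

Compound list
1 | 5-bromo-2-hydroxy-4-methoxybenzaldehyde | COc1cc(O)c(C=O)cc1Br | starting material
2 | ethyl (Z)-3-(5-bromo-2-hydroxy-4-methoxyphenyl)prop-2-enoate (formed with its E isomer, which equilibrates) | CCOC(=O)/C=C\c1cc(Br)c(OC)cc1O | intermediate
3 | 6-bromo-7-methoxy-2H-chromen-2-one | COc1cc2oc(=O)ccc2cc1Br | intermediate
4 | tert-butyl 2-(7-methoxy-2-oxo-2H-chromen-6-yl)acetate | COc1cc2oc(=O)ccc2cc1CC(=O)OC(C)(C)C | intermediate
5 | 2-(7-methoxy-2-oxo-2H-chromen-6-yl)acetic acid | COc1cc2oc(=O)ccc2cc1CC(=O)O | intermediate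
6 | (2E)-3-methylpent-2-en-4-yn-1-ol | OC/C=C(C)/C#C | starting material
7 | (2E,4E)-3-methyl-5-(tributylstannyl)penta-2,4-dien-1-ol | OC/C=C(C)/C=C/[Sn](CCCC)(CCCC)CCCC | intermediate
8 | 6-[(1E,3E)-5-hydroxy-3-methylpenta-1,3-dienyl]-7-methoxy-2H-chromen-2-one | OC/C=C(C)/C=C/c1cc2ccc(=O)oc2cc1OC | intermediate
9 | (2E,4E)-5-(7-methoxy-2-oxo-2H-chromen-6-yl)-3-methylpenta-2,4-dienyl 2-(7-methoxy-2-oxo-2H-chromen-6-yl)acetate | COc1cc2oc(=O)ccc2cc1CC(=O)OC/C=C(C)/C=C/c1cc2ccc(=O)oc2cc1OC | intermediate
10 | boron enolate of 9: ketene acetal with the aryl group cis to O–B, boron carried in the trans-4,5-diphenyl-1,3-bis(arylsulfonyl)-1,3,2-diazaborolidine (hand of this ring not drawn here or in 11) | COc1cc2oc(=O)ccc2cc1/C=C(\OB1N(S(=O)(=O)c2cc(cc(c2)C(F)(F)F)C(F)(F)F)C(c2ccccc2)C(c2ccccc2)N1S(=O)(=O)c1cc(cc(c1)C(F)(F)F)C(F)(F)F)OC/C=C(C)/C=C/c1cc2ccc(=O)oc2cc1OC | intermediate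
11 | O-diazaborolidinyl ester (boryl ester) of acid 12 | O=C(OB1N(S(=O)(=O)c2cc(cc(c2)C(F)(F)F)C(F)(F)F)C(c2ccccc2)C(c2ccccc2)N1S(=O)(=O)c1cc(cc(c1)C(F)(F)F)C(F)(F)F)[C@H](c1cc2ccc(=O)oc2cc1OC)[C@](C)(C=C)/C=C/c1cc2ccc(=O)oc2cc1OC | intermediate
12 | (2S,3R)-2-(7-methoxy-2-oxo-2H-chromen-6-yl)-3-[(E)-2-(7-methoxy-2-oxo-2H-chromen-6-yl)ethenyl]-3-methylpent-4-enoic acid | OC(=O)[C@H](c1cc2ccc(=O)oc2cc1OC)[C@](C)(C=C)/C=C/c1cc2ccc(=O)oc2cc1OC | intermediate
13 | acid chloride of 12, (2S,3R) | ClC(=O)[C@H](c1cc2ccc(=O)oc2cc1OC)[C@](C)(C=C)/C=C/c1cc2ccc(=O)oc2cc1OC | intermediate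
14 | (2S,3R)-2-(7-methoxy-2-oxo-2H-chromen-6-yl)-3-[(E)-2-(7-methoxy-2-oxo-2H-chromen-6-yl)ethenyl]-3-methylpent-4-enal | O=C[C@H](c1cc2ccc(=O)oc2cc1OC)[C@](C)(C=C)/C=C/c1cc2ccc(=O)oc2cc1OC | intermediate
15 | 6-[(2Z,4S,5R)-2-iodo-5-[(E)-2-(7-methoxy-2-oxo-2H-chromen-6-yl)ethenyl]-5-methylhepta-2,6-dien-4-yl]-7-methoxy-2H-chromen-2-one | C/C(I)=C/[C@H](c1cc2ccc(=O)oc2cc1OC)[C@](C)(C=C)/C=C/c1cc2ccc(=O)oc2cc1OC | intermediate
16 | B-alkyl-9-borabicyclo[3.3.1]nonane from anti-Markovnikov hydroboration of the vinyl group of 15 (configuration as in 15) | C/C(I)=C/[C@H](c1cc2ccc(=O)oc2cc1OC)[C@](C)(CCB1C2CCCC1CCC2)/C=C/c1cc2ccc(=O)oc2cc1OC | intermediate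
17 | 6-[(1S,6R)-6-[(E)-2-(7-methoxy-2-oxo-2H-chromen-6-yl)ethenyl]-3,6-dimethylcyclohex-2-en-1-yl]-7-methoxy-2H-chromen-2-one | COc1cc2oc(=O)ccc2cc1/C=C/[C@@]1(C)CCC(C)=C[C@@H]1c1cc2ccc(=O)oc2cc1OC | target

Total step count: 10. Longest linear sequence: 8 steps (1, 2, 3, 6, 7, 8, 9, 10).

Steps most likely to fail

Step 7. The Lewis-acidic boron bromide may ionise the electron-rich dienylic C–O bond instead of enolising the ester, and the facial selectivity on an arylacetate may be low. Fallback: from ester 9, enolisation with KN(SiMe3)2 and Me3SiCl (toluene–THF, −78 °C) should give the (Z)-silyl ketene acetal F1, which rearranges at room temperature through the same chair to the trimethylsilyl ester F2 and its mirror image F3. Acidic work-up gives acid 12 together with its enantiomer F4, and separation on a chiral stationary phase (or crystallisation of a salt with a chiral amine) returns to 12.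

Step 10. Oxidative addition may be followed by Heck-type insertion into the styryl group before the hindered borane transmetallates, and the aqueous base may open the lactones or cause protodeboronation. Fallback: from borane 16, oxidation with NaBO3·4H2O should give the primary alcohol F5, and an Appel reaction (I2, PPh3, imidazole) the primary iodide F6. Zinc insertion into the alkyl iodide (Zn, LiCl, THF, rt; the alkenyl iodide reacts far more slowly) gives the alkylzinc iodide F7, which closes the same C3–C4 bond by a base-free intramolecular Negishi coupling (Pd2(dba)3, tri(2-furyl)phosphine) and returns to 17.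

Step 9. The basic ylide may enolise the hindered α-aryl aldehyde, which would epimerise the aryl-bearing centre, and the Z selectivity may erode. Fallback: from aldehyde 14, Ramirez olefination (CBr4, PPh3, CH2Cl2, 0 °C) should give the 1,1-dibromoalkene F8 without base. Trans-selective Negishi monomethylation (MeZnCl, PdCl2(DPEphos), THF) replaces the bromine trans to the chain and gives the (Z)-2-bromoalkene F9. Hydroboration to the borane F10 and coupling as in step 10 return to 17.

Further compounds
F1 | step 7 | (Z)-trimethylsilyl ketene acetal of ester 9 (aryl cis to O–Si) | COc1cc2oc(=O)ccc2cc1/C=C(\O[Si](C)(C)C)OC/C=C(C)/C=C/c1cc2ccc(=O)oc2cc1OC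
F2 | step 7 | trimethylsilyl ester of acid 12, (2S,3R) | C[Si](C)(C)OC(=O)[C@H](c1cc2ccc(=O)oc2cc1OC)[C@](C)(C=C)/C=C/c1cc2ccc(=O)oc2cc1OC
F3 | step 7 | trimethylsilyl ester of the enantiomeric acid, (2R,3S) | C[Si](C)(C)OC(=O)[C@@H](c1cc2ccc(=O)oc2cc1OC)[C@@](C)(C=C)/C=C/c1cc2ccc(=O)oc2cc1OC
F4 | step 7 | (2R,3S)-enantiomer of acid 12 | OC(=O)[C@@H](c1cc2ccc(=O)oc2cc1OC)[C@@](C)(C=C)/C=C/c1cc2ccc(=O)oc2cc1OC
F5 | step 10 | primary alcohol from oxidation of 16 (2-hydroxyethyl group on the quaternary carbon, configuration as in 15) | C/C(I)=C/[C@H](c1cc2ccc(=O)oc2cc1OC)[C@](C)(CCO)/C=C/c1cc2ccc(=O)oc2cc1OC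
F6 | step 10 | primary iodide (2-iodoethyl group on the quaternary carbon, configuration as in 15) | C/C(I)=C/[C@H](c1cc2ccc(=O)oc2cc1OC)[C@](C)(CCI)/C=C/c1cc2ccc(=O)oc2cc1OC
F7 | step 10 | alkylzinc iodide from F6 | C/C(I)=C/[C@H](c1cc2ccc(=O)oc2cc1OC)[C@](C)(CC[Zn]I)/C=C/c1cc2ccc(=O)oc2cc1OC
F8 | step 9 | 1,1-dibromoalkene from 14, (3S,4R)-1,1-dibromo-3-aryl-4-methyl-4-styryl-hexa-1,5-diene | BrC(Br)=C[C@H](c1cc2ccc(=O)oc2cc1OC)[C@](C)(C=C)/C=C/c1cc2ccc(=O)oc2cc1OC
F9 | step 9 | (Z)-2-bromoalkene, bromo analogue of 15 | C/C(Br)=C/[C@H](c1cc2ccc(=O)oc2cc1OC)[C@](C)(C=C)/C=C/c1cc2ccc(=O)oc2cc1OC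
F10 | step 9 | B-alkyl-9-borabicyclo[3.3.1]nonane from F9, bromo analogue of 16 | C/C(Br)=C/[C@H](c1cc2ccc(=O)oc2cc1OC)[C@](C)(CCB1C2CCCC1CCC2)/C=C/c1cc2ccc(=O)oc2cc1OC
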